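**Retrosynthetic overview**

1. Target and atom labels: an oxolane (O1, C2–C5) carries ring B at C2, CH2OH at C3, and OH plus the ring A benzyl group at C4 (2R,3R,4S; the three carbon substituents are all cis). Ring B is fused to a cis-2,3-dihydrobenzofuran (O1', C2' bearing ring C, C3' bearing CH2OH; 2'R,3'R).
2. The plan rests on the C2'–C3' bond of the dihydrofuran ring. If O1' is kept as the ring C benzylic ether of the ring B phenol, its O–CH2 carbon (future C2') lies 1,5 to the α-carbon of a ring B aryl diazoacetate (future C3'). A chiral dirhodium carbenoid then closes this ring by C–H insertion, cis under kinetic control, as the last C–C bond.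
3. The diazoacetate comes from an aryl bromide (carried from 5-bromovanillin) by palladium-catalysed coupling with a zinc ester enolate, then diazo transfer.
4. The oxolane comes from O1–C5 etherification of a 1,4-diol. The diol comes from a cis-γ-aryl-β-(silyloxymethyl)butyrolactone whose enolate is benzylated and then hydroxylated on the face away from the C2 and C3 substituents (sets C4).
5. C2 and C3 come from an auxiliary-controlled anti-aldol of the ring B aldehyde with a pent-4-enoyl imide. Ring order: lactone template, then oxolane, then dihydrofuran.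

Key step: step 15

Assumption: the sense of induction in steps 4 and 15 follows the accepted models (chelated Z-enolate attacked anti to the auxiliary benzyl group; (S)-phthaloyl-tert-leucinate ligands giving the 2'R cis product, as with simpler 2-benzyloxyphenyl diazoacetates). If either were opposite, the enantiomeric auxiliary or catalyst would be used.

Abbreviations: ArB = 3-bromo-4-{[4-(benzyloxy)-3-methoxyphenyl]methoxy}-5-methoxyphenyl; VB = 4-(benzyloxy)-3-methoxybenzyl; TBS = tert-butyldimethylsilyl; TES = triethylsilyl.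

**Route**

Step 1
Reactants: 1 4-(benzyloxy)-3-methoxybenzyl alcohol
Product: 2 4-(benzyloxy)-3-methoxybenzyl bromide
Conditions: PBr3, Et2O, 0 °C
Reagents that add atoms: phosphorus tribromide, BrP(Br)Br
Why: Bromination of a primary benzylic alcohol with PBr3 (SN2 displacement of the phosphite ester by bromide) should be clean at 0 °C; the electron-rich bromide is used at once in steps 2 and 8.

Step 2
Reactants: 3 5-bromovanillin; 2 4-(benzyloxy)-3-methoxybenzyl bromide
Product: 4 3-bromo-4-{[4-(benzyloxy)-3-methoxyphenyl]methoxy}-5-methoxybenzaldehyde (ArB–CHO)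
Conditions: K2CO3, DMF, 50 °C
Reagents that add atoms: none
Why: Williamson ether synthesis; the phenol flanked by Br and OMe is acidic and its phenoxide should be alkylated by the benzylic bromide without touching the aldehyde.

Step 3
Reactants: 5 (R)-4-benzyloxazolidin-2-one; 6 pent-4-enoyl chloride
Product: 7 (R)-4-benzyl-3-(pent-4-enoyl)oxazolidin-2-one
Conditions: n-BuLi, THF, −78 °C; then 6, −78 → 0 °C
Reagents that add atoms: none
Why: N-acylation of the lithiated oxazolidinone by an acid chloride, the standard preparation of N-acyl oxazolidinone imides.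

Step 4
Reactants: 4 ArB–CHO; 7 (R)-4-benzyl-3-(pent-4-enoyl)oxazolidin-2-one
Product: 9 (4R)-4-benzyl-3-[(2S,3R)-2-allyl-3-ArB-3-hydroxypropanoyl]oxazolidin-2-one (anti-aldol adduct), via aldol trimethylsilyl ether 8 (not isolated)
Conditions: MgCl2 (20 mol %), Et3N, Me3SiCl, EtOAc, rt; then 1 M HCl, THF, 0 °C
Reagents that add atoms: none
Why: MgCl2-catalysed anti-aldol addition of an N-acyl oxazolidinone to a non-enolisable aromatic aldehyde (Evans anti-aldol): the magnesium-chelated Z-enolate of the (R)-auxiliary should be attacked on the face away from its benzyl group (sets C3) through the boat-like transition state leading to the anti adduct (sets C2 as R), and silylation of the aldolate makes the addition irreversible.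

Step 5
Reactants: 9 anti-aldol adduct
Product: 10 (1R,2R)-1-ArB-2-(prop-2-en-1-yl)propane-1,3-diol
Conditions: LiBH4, Et2O, H2O (1 equiv), 0 °C
Reagents that add atoms: none
Why: Reductive cleavage of the imide by LiBH4 should give the primary alcohol and the recoverable auxiliary without touching the stereocentres, the alkene or the aryl bromide.

Step 6
Reactants: 10 diol
Product: 11 (1R,2R)-1-ArB-2-[(tert-butyldimethylsilyloxy)methyl]pent-4-en-1-ol
Conditions: t-BuMe2SiCl, imidazole, CH2Cl2, 0 °C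
Reagents that add atoms: tert-butyldimethylsilyl chloride, CC(C)(C)[Si](C)(C)Cl
Why: Selective silylation of the primary hydroxyl over the hindered secondary benzylic one.

Step 7
Reactants: 11 mono-TBS ether
Product: 13 (4R,5R)-5-ArB-4-[(tert-butyldimethylsilyloxy)methyl]oxolan-2-one (cis lactone), via lactol 12 (not isolated)
Conditions: OsO4 (2 mol %), NaIO4, 2,6-lutidine, dioxane–H2O, rt; then (n-Pr)4N[RuO4] (5 mol %), N-methylmorpholine N-oxide, 4 Å sieves, CH2Cl2, rt
Reagents that add atoms: osmium tetroxide, O=[Os](=O)(=O)=O (catalytic oxygen carrier); sodium periodate, [Na+].[O-]I(=O)(=O)=O (terminal oxidant)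
Why: Lemieux–Johnson cleavage of the terminal alkene gives an aldehyde that the C2 hydroxyl traps as the five-membered lactol, and Ley–Griffith perruthenate oxidation of the lactol should give the cis-γ-aryl lactone with C2 and C3 untouched.

Step 8
Reactants: 13 cis lactone; 2 4-(benzyloxy)-3-methoxybenzyl bromide
Product: 14 (3S,4R,5R)-5-ArB-3-VB-4-[(tert-butyldimethylsilyloxy)methyl]oxolan-2-one (3,4-trans)
Conditions: LiN(SiMe3)2, THF, −78 °C; then 2, −78 → −30 °C
Reagents that add atoms: none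
Why: Alkylation of the lactone lithium enolate with a benzylic bromide, expected anti to the C3 substituent; this configuration at the lactone α-carbon is provisional and is re-set in step 9.

Step 9
Reactants: 14 α-benzyl lactone
Product: 15 (3S,4R,5R)-5-ArB-3-VB-3-hydroxy-4-[(tert-butyldimethylsilyloxy)methyl]oxolan-2-one (OH trans to CH2OTBS and ArB)
Conditions: KN(SiMe3)2, THF, −78 °C; then 3-phenyl-2-(phenylsulfonyl)oxaziridine, −78 °C
Reagents that add atoms: 3-phenyl-2-(phenylsulfonyl)oxaziridine (Davis reagent), O=S(=O)(c1ccccc1)N1OC1c1ccccc1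
Why: Davis hydroxylation of the tetrasubstituted lactone enolate: oxygen should be delivered to the face opposite the cis aryl and silyloxymethyl groups, so the hydroxyl at the future C4 ends trans to them and the benzyl group cis (C4 = S), as in α-hydroxylations of α-benzyl-β-substituted butyrolactones.

Step 10
Reactants: 15 α-hydroxy lactone
Product: 16 triethylsilyl ether of 15, (3S,4R,5R)-5-ArB-3-VB-4-[(tert-butyldimethylsilyloxy)methyl]-3-(triethylsilyloxy)oxolan-2-one
Conditions: Et3SiOSO2CF3, 2,6-lutidine, CH2Cl2, −78 → 0 °C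
Reagents that add atoms: triethylsilyl trifluoromethanesulfonate, CC[Si](CC)(CC)OS(=O)(=O)C(F)(F)F
Why: Silylation of a hindered tertiary alcohol with a silyl triflate; the ether prevents epoxide formation in step 12 and O–H insertion in step 15.

Step 11
Reactants: 16 silylated lactone
Product: 17 (1R,2R,3S)-1-ArB-3-VB-2-[(tert-butyldimethylsilyloxy)methyl]-3-(triethylsilyloxy)butane-1,4-diol
Conditions: LiAlH4, THF, −20 → 0 °C
Reagents that add atoms: none
Why: Hydride reduction of the lactone to the 1,4-diol; at low temperature the silyl ethers and the aryl bromide should survive.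

Step 12
Reactants: 17 1,4-diol
Product: 19 (2R,3R,4S)-2-ArB-4-VB-3-[(tert-butyldimethylsilyloxy)methyl]-4-(triethylsilyloxy)oxolane, via primary tosylate 18 (not isolated)
Conditions: TsCl (1.2 equiv), pyridine, DMAP (cat.), 0 → 60 °C
Reagents that add atoms: none
Why: Selective sulfonylation of the primary hydroxyl followed by intramolecular Williamson displacement (5-exo-tet) by the C2 hydroxyl forms O1–C5 with retention at benzylic C2, so the cis C2/C3 relation is kept and no benzylic cation is involved.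

Step 13
Reactants: 19 oxolane aryl bromide
Product: 20 methyl 2-{2-(VB-oxy)-3-methoxy-5-[(2R,3R,4S)-4-VB-3-(TBSO-methyl)-4-(TESO)oxolan-2-yl]phenyl}acetate
Conditions: BrZnCH2CO2Me (from BrCH2CO2Me, Zn, THF), Pd(dba)2 (2 mol %), P(t-Bu)3 (2 mol %), THF, rt → 50 °C
Reagents that add atoms: methyl bromozincacetate, COC(=O)C[Zn]Br
Why: Palladium-catalysed α-arylation of an ester as its zinc (Reformatsky) enolate, a Negishi-type coupling from zerovalent palladium that runs under neutral conditions and should tolerate the silyl and benzyl ethers.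

Step 14
Reactants: 20 methyl arylacetate
Product: 21 methyl 2-diazo-2-{2-(VB-oxy)-3-methoxy-5-[(2R,3R,4S)-4-VB-3-(TBSO-methyl)-4-(TESO)oxolan-2-yl]phenyl}acetate
Conditions: 4-AcNHC6H4SO2N3, DBU, MeCN, 0 °C → rt
Reagents that add atoms: 4-acetamidobenzenesulfonyl azide, CC(=O)Nc1ccc(S(=O)(=O)N=[N+]=[N-])cc1
Why: Regitz diazo transfer to the benzylic ester position gives the donor/acceptor diazo compound.

Step 15
Reactants: 21 aryl diazoacetate
Product: 22 methyl (2R,3S)-2-[4-(benzyloxy)-3-methoxyphenyl]-7-methoxy-5-[(2R,3R,4S)-4-VB-3-(TBSO-methyl)-4-(TESO)oxolan-2-yl]-2,3-dihydro-1-benzofuran-3-carboxylate (cis)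
Conditions: dirhodium tetrakis[N-phthaloyl-(S)-tert-leucinate], Rh2(S-PTTL)4 (2 mol %), toluene, −60 °C, slow addition of 21
Reagents that add atoms: none
Why: The divalent rhodium catalyst expels N2 from 21 to give a donor/acceptor carbenoid on the ring B carbon ortho to the benzylic ether, and the carbenoid carbon (future C3') inserts into one O–CH2 hydrogen of that ether through a three-centre, hydride-transfer-like transition state, forming the C2'–C3' bond. The closest known reaction type is the dirhodium carboxylate-catalysed intramolecular C–H insertion of 2-(benzyloxy)phenyl diazoacetates to cis-2-aryl-2,3-dihydrobenzofuran-3-carboxylates. The dihydrofuran ring closes by 1,5 C–H insertion through a five-membered array (C3', C3a, C7a, O1', C2'). C2' and C3' are both set by the chiral phthaloyl-tert-leucinate ligands, which select the carbenoid face and one of the two methylene hydrogens; cis is the kinetic outcome of this insertion, and the (S)-ligands are expected to give 2'R by analogy with simpler aryl cases. The step needs chemoselectivity for this one C–H bond, which is secured because it is activated by both the ether oxygen and the electron-rich ring C and is the only activated C–H that can reach the carbenoid in a five-membered array (the oxolane C2–H and the methoxy C–H bonds would have to bridge meta positions of ring B). Low temperature and neutral work-up should keep the epimerisable C3' cis.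

Step 16
Reactants: 22 cis ester
Product: 23 {(2R,3R)-2-[4-(benzyloxy)-3-methoxyphenyl]-7-methoxy-5-[(2R,3R,4S)-4-VB-3-(TBSO-methyl)-4-(TESO)oxolan-2-yl]-2,3-dihydro-1-benzofuran-3-yl}methanol
Conditions: i-Bu2AlH, CH2Cl2, −78 → −40 °C
Reagents that add atoms: none
Why: Low-temperature, non-basic hydride reduction of the ester to the primary alcohol should leave C3' (benzylic and α to the ester) unepimerised.

Step 17
Reactants: 23 bis-silyl ether
Product: 24 tri-O-benzyl target, (2R,3R,4S)-oxolane with free C3 CH2OH, C4 OH and C3' CH2OH, the three phenols as benzyl ethers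
Conditions: Bu4NF, THF, 0 °C → rt
Reagents that add atoms: none
Why: Fluoride cleavage of the primary TBS and tertiary TES ethers; with the phenols still benzylated no phenoxide can open the dihydrofuran.

Step 18
Reactants: 24 tri-O-benzyl target
Product: 25 CNP0284796.1
Conditions: H2 (1 atm), Pd/C (10 wt %), EtOAc–MeOH, rt, stopped after uptake of 3 equiv
Reagents that add atoms: none
Why: Hydrogenolysis of the three aryl benzyl ethers under neutral conditions is much faster than cleavage of the two cyclic benzylic C–O bonds, as is usual for dihydrobenzofuran neolignans.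

**Compound list**

1 | 4-(benzyloxy)-3-methoxybenzyl alcohol | COc1cc(CO)ccc1OCc1ccccc1 | starting material
2 | 4-(benzyloxy)-3-methoxybenzyl bromide | COc1cc(CBr)ccc1OCc1ccccc1 | intermediate
3 | 5-bromovanillin (3-bromo-4-hydroxy-5-methoxybenzaldehyde) | COc1cc(C=O)cc(Br)c1O | starting material
4 | 3-bromo-4-{[4-(benzyloxy)-3-methoxyphenyl]methoxy}-5-methoxybenzaldehyde | COc1cc(C=O)cc(Br)c1OCc1ccc(OCc2ccccc2)c(OC)c1 | intermediate
5 | (R)-4-benzyloxazolidin-2-one | O=C1N[C@H](Cc2ccccc2)CO1 | starting material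
6 | pent-4-enoyl chloride | C=CCCC(Cl)=O | starting material
7 | (R)-4-benzyl-3-(pent-4-enoyl)oxazolidin-2-one | C=CCCC(=O)N1[C@H](Cc2ccccc2)COC1=O | intermediate
8 | O-trimethylsilyl ether of anti-aldol adduct 9 | C=CC[C@H](C(=O)N1[C@H](Cc2ccccc2)COC1=O)[C@@H](O[Si](C)(C)C)c1cc(OC)c(OCc2ccc(OCc3ccccc3)c(OC)c2)c(Br)c1 | intermediate
9 | (4R)-4-benzyl-3-[(2S,3R)-2-allyl-3-ArB-3-hydroxypropanoyl]oxazolidin-2-one | C=CC[C@H](C(=O)N1[C@H](Cc2ccccc2)COC1=O)[C@@H](O)c1cc(OC)c(OCc2ccc(OCc3ccccc3)c(OC)c2)c(Br)c1 | intermediate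
10 | (1R,2R)-1-ArB-2-(prop-2-en-1-yl)propane-1,3-diol | C=CC[C@H](CO)[C@@H](O)c1cc(OC)c(OCc2ccc(OCc3ccccc3)c(OC)c2)c(Br)c1 | intermediate
11 | (1R,2R)-1-ArB-2-[(tert-butyldimethylsilyloxy)methyl]pent-4-en-1-ol | C=CC[C@H](CO[Si](C)(C)C(C)(C)C)[C@@H](O)c1cc(OC)c(OCc2ccc(OCc3ccccc3)c(OC)c2)c(Br)c1 | intermediate
12 | (4R,5R)-5-ArB-4-[(tert-butyldimethylsilyloxy)methyl]oxolan-2-ol (lactol, anomer mixture) | OC1O[C@@H](c2cc(OC)c(OCc3ccc(OCc4ccccc4)c(OC)c3)c(Br)c2)[C@@H](CO[Si](C)(C)C(C)(C)C)C1 | intermediate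
13 | (4R,5R)-5-ArB-4-[(tert-butyldimethylsilyloxy)methyl]oxolan-2-one (cis) | O=C1O[C@@H](c2cc(OC)c(OCc3ccc(OCc4ccccc4)c(OC)c3)c(Br)c2)[C@@H](CO[Si](C)(C)C(C)(C)C)C1 | intermediate
14 | (3S,4R,5R)-5-ArB-3-VB-4-[(tert-butyldimethylsilyloxy)methyl]oxolan-2-one | O=C1O[C@@H](c2cc(OC)c(OCc3ccc(OCc4ccccc4)c(OC)c3)c(Br)c2)[C@@H](CO[Si](C)(C)C(C)(C)C)[C@@H]1Cc1ccc(OCc2ccccc2)c(OC)c1 | intermediate
15 | (3S,4R,5R)-5-ArB-3-VB-3-hydroxy-4-[(tert-butyldimethylsilyloxy)methyl]oxolan-2-one | O=C1O[C@@H](c2cc(OC)c(OCc3ccc(OCc4ccccc4)c(OC)c3)c(Br)c2)[C@@H](CO[Si](C)(C)C(C)(C)C)[C@@]1(O)Cc1ccc(OCc2ccccc2)c(OC)c1 | intermediate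
16 | (3S,4R,5R)-5-ArB-3-VB-4-[(tert-butyldimethylsilyloxy)methyl]-3-(triethylsilyloxy)oxolan-2-one | O=C1O[C@@H](c2cc(OC)c(OCc3ccc(OCc4ccccc4)c(OC)c3)c(Br)c2)[C@@H](CO[Si](C)(C)C(C)(C)C)[C@@]1(O[Si](CC)(CC)CC)Cc1ccc(OCc2ccccc2)c(OC)c1 | intermediate
17 | (1R,2R,3S)-1-ArB-3-VB-2-[(tert-butyldimethylsilyloxy)methyl]-3-(triethylsilyloxy)butane-1,4-diol | COc1cc(C[C@@](O[Si](CC)(CC)CC)(CO)[C@H](CO[Si](C)(C)C(C)(C)C)[C@@H](O)c2cc(OC)c(OCc3ccc(OCc4ccccc4)c(OC)c3)c(Br)c2)ccc1OCc1ccccc1 | intermediate
18 | 4-O-(p-toluenesulfonate) of diol 17 (primary tosylate) | COc1cc(C[C@@](O[Si](CC)(CC)CC)(COS(=O)(=O)c2ccc(C)cc2)[C@H](CO[Si](C)(C)C(C)(C)C)[C@@H](O)c2cc(OC)c(OCc3ccc(OCc4ccccc4)c(OC)c3)c(Br)c2)ccc1OCc1ccccc1 | intermediate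
19 | (2R,3R,4S)-2-ArB-4-VB-3-[(tert-butyldimethylsilyloxy)methyl]-4-(triethylsilyloxy)oxolane | COc1cc(C[C@@]2(O[Si](CC)(CC)CC)CO[C@@H](c3cc(OC)c(OCc4ccc(OCc5ccccc5)c(OC)c4)c(Br)c3)[C@H]2CO[Si](C)(C)C(C)(C)C)ccc1OCc1ccccc1 | intermediate
20 | methyl arylacetate (Br of 19 replaced by CH2CO2Me) | COc1cc(C[C@@]2(O[Si](CC)(CC)CC)CO[C@@H](c3cc(OC)c(OCc4ccc(OCc5ccccc5)c(OC)c4)c(CC(=O)OC)c3)[C@H]2CO[Si](C)(C)C(C)(C)C)ccc1OCc1ccccc1 | intermediate
21 | methyl aryl(diazo)acetate, key-step precursor | COc1cc(C[C@@]2(O[Si](CC)(CC)CC)CO[C@@H](c3cc(OC)c(OCc4ccc(OCc5ccccc5)c(OC)c4)c(C(=[N+]=[N-])C(=O)OC)c3)[C@H]2CO[Si](C)(C)C(C)(C)C)ccc1OCc1ccccc1 | intermediate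
22 | methyl (2R,3S)-cis-2-aryl-2,3-dihydrobenzofuran-3-carboxylate on the protected oxolane | COc1cc(C[C@@]2(O[Si](CC)(CC)CC)CO[C@@H](c3cc(OC)c4c(c3)[C@H](C(=O)OC)[C@H](c3ccc(OCc5ccccc5)c(OC)c3)O4)[C@H]2CO[Si](C)(C)C(C)(C)C)ccc1OCc1ccccc1 | intermediate
23 | (2'R,3'R)-3'-hydroxymethyl dihydrobenzofuran, bis-silyl ether | COc1cc(C[C@@]2(O[Si](CC)(CC)CC)CO[C@@H](c3cc(OC)c4c(c3)[C@H](CO)[C@H](c3ccc(OCc5ccccc5)c(OC)c3)O4)[C@H]2CO[Si](C)(C)C(C)(C)C)ccc1OCc1ccccc1 | intermediate
24 | tri-O-benzyl ether of the target | COc1cc(C[C@@]2(O)CO[C@@H](c3cc(OC)c4c(c3)[C@H](CO)[C@H](c3ccc(OCc5ccccc5)c(OC)c3)O4)[C@H]2CO)ccc1OCc1ccccc1 | intermediate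
25 | CNP0284796.1, (3S,4R,5R)-5-[(2R,3R)-2-(4-hydroxy-3-methoxyphenyl)-3-(hydroxymethyl)-7-methoxy-2,3-dihydro-1-benzofuran-5-yl]-3-(4-hydroxy-3-methoxybenzyl)-4-(hydroxymethyl)oxolan-3-ol | COc1cc(C[C@@]2(O)CO[C@@H](c3cc(OC)c4c(c3)[C@H](CO)[C@H](c3ccc(O)c(OC)c3)O4)[C@H]2CO)ccc1O | target

**Step count**

Total: 18 steps. Longest linear sequence: 17 steps (1 → 2 → 4 → 9 → … → 25; steps 1, 2 and 4–18).

**Steps most likely to fail**

Step 15. The catalyst may lose control of which carbenoid face and which methylene hydrogen react. This could come from a mismatched pairing with the oxolane centres or from substrate ether oxygens occupying the axial sites of the dirhodium core, and would give trans or 2'S material; carbenoid dimerisation could also compete. The fallback adds a covalently bound second control element. Setting out from 20, LiOH in THF–H2O would give the arylacetic acid F1. Esterification (EDC, DMAP) with (S)-2-hydroxy-1-(pyrrolidin-1-yl)propan-1-one would give the lactamide ester F2, and diazo transfer (4-acetamidobenzenesulfonyl azide, DBU) the diazo ester F3. Insertion with Rh2(S-PTTL)4 under double stereodifferentiation should give the cis-dihydrobenzofuran lactamide ester F4. LiBH4 then cleaves the auxiliary ester and the route is rejoined at 23.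

Step 4. Addition to the electron-rich, hindered aldehyde may be slow and reversible before silylation, eroding the anti selectivity or the facial control, and retro-aldol cleavage may occur on desilylation. The fallback sets the two centres one after the other. Setting out from 4, Reformatsky addition (Zn, ethyl bromoacetate, THF) would give the racemic β-hydroxy ester F5, and Dess–Martin oxidation the β-keto ester F6. Asymmetric transfer hydrogenation with RuCl[(R,R)-TsDPEN](p-cymene) in HCO2H–Et3N should give the (R)-β-hydroxy ester F7. Frater–Seebach alkylation of its dianion (LDA, 2.2 equiv, THF, −78 → −20 °C; allyl bromide) should give the anti 2-allyl ester F8. LiAlH4 reduction rejoins the route at 10.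

Step 13. Oxidative addition and transmetalation at the ortho-alkoxy, electron-rich bromide may be slow, so that protodebromination or palladium-mediated C–H arylation of the neighbouring benzylic ether ring takes over. The fallback builds the acetate from an allyl group. Setting out from 19, Stille coupling with allyltributylstannane (Pd(PPh3)4, toluene, 100 °C) would give the allylarene F9. Lemieux–Johnson cleavage (OsO4 cat., NaIO4, 2,6-lutidine) would give the arylacetaldehyde F10. Oxidative esterification (I2, KOH, MeOH, 0 °C) rejoins the route at 20.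

**Further compounds**

F1 | step 15 | arylacetic acid corresponding to 20 | COc1cc(C[C@@]2(O[Si](CC)(CC)CC)CO[C@@H](c3cc(OC)c(OCc4ccc(OCc5ccccc5)c(OC)c4)c(CC(=O)O)c3)[C@H]2CO[Si](C)(C)C(C)(C)C)ccc1OCc1ccccc1
F2 | step 15 | (S)-1-oxo-1-(pyrrolidin-1-yl)propan-2-yl arylacetate (lactamide ester) | COc1cc(C[C@@]2(O[Si](CC)(CC)CC)CO[C@@H](c3cc(OC)c(OCc4ccc(OCc5ccccc5)c(OC)c4)c(CC(=O)O[C@@H](C)C(=O)N4CCCC4)c3)[C@H]2CO[Si](C)(C)C(C)(C)C)ccc1OCc1ccccc1
F3 | step 15 | lactamide aryl(diazo)acetate | COc1cc(C[C@@]2(O[Si](CC)(CC)CC)CO[C@@H](c3cc(OC)c(OCc4ccc(OCc5ccccc5)c(OC)c4)c(C(=[N+]=[N-])C(=O)O[C@@H](C)C(=O)N4CCCC4)c3)[C@H]2CO[Si](C)(C)C(C)(C)C)ccc1OCc1ccccc1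
F4 | step 15 | lactamide ester of the cis-(2R,3S)-dihydrobenzofuran-3-carboxylic acid | COc1cc(C[C@@]2(O[Si](CC)(CC)CC)CO[C@@H](c3cc(OC)c4c(c3)[C@H](C(=O)O[C@@H](C)C(=O)N5CCCC5)[C@H](c3ccc(OCc5ccccc5)c(OC)c3)O4)[C@H]2CO[Si](C)(C)C(C)(C)C)ccc1OCc1ccccc1
F5 | step 4 | ethyl 3-ArB-3-hydroxypropanoate (racemic) | CCOC(=O)CC(O)c1cc(OC)c(OCc2ccc(OCc3ccccc3)c(OC)c2)c(Br)c1
F6 | step 4 | ethyl 3-ArB-3-oxopropanoate | CCOC(=O)CC(=O)c1cc(OC)c(OCc2ccc(OCc3ccccc3)c(OC)c2)c(Br)c1
F7 | step 4 | ethyl (3R)-3-ArB-3-hydroxypropanoate | CCOC(=O)C[C@@H](O)c1cc(OC)c(OCc2ccc(OCc3ccccc3)c(OC)c2)c(Br)c1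
F8 | step 4 | ethyl (2S,3R)-2-allyl-3-ArB-3-hydroxypropanoate (anti) | CCOC(=O)[C@@H](CC=C)[C@@H](O)c1cc(OC)c(OCc2ccc(OCc3ccccc3)c(OC)c2)c(Br)c1
F9 | step 13 | allylarene (Br of 19 replaced by allyl) | COc1cc(C[C@@]2(O[Si](CC)(CC)CC)CO[C@@H](c3cc(OC)c(OCc4ccc(OCc5ccccc5)c(OC)c4)c(CC=C)c3)[C@H]2CO[Si](C)(C)C(C)(C)C)ccc1OCc1ccccc1
F10 | step 13 | arylacetaldehyde (Br of 19 replaced by CH2CHO) | COc1cc(C[C@@]2(O[Si](CC)(CC)CC)CO[C@@H](c3cc(OC)c(OCc4ccc(OCc5ccccc5)c(OC)c4)c(CC=O)c3)[C@H]2CO[Si](C)(C)C(C)(C)C)ccc1OCc1ccccc1
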